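The synthesis rests on the C2–C3 bond of the tridecane chain, between the acetoxy-bearing stereocentre C2 and the first CH2 of the undecyl tail. The key step exploits the C2–O acetate itself. 2-[3-(Benzyloxy)-5-methoxyphenyl]acetaldehyde and acetyl bromide give a racemic 1-bromoalkyl acetate. A catalyst made from NiBr2·glyme and a chiral bis(oxazoline), with (EtO)3SiH as hydride source, joins it enantioconvergently to undec-1-ene through an α-acetoxy radical. One operation therefore forms the C2–C3 bond, sets the (R) centre and installs the acetate. The benzene ring enters as a benzyl-protected aryl bromide, homologated by two carbons; hydrogenolysis of the benzyl ether ends the route.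

Key step: step 4

Remark: the stereocentre of the target is read from the SMILES as (R) (priorities OAc > CH2Ar > undecyl > H); both antipodes of the bis(oxazoline) ligand class are taken as available, and the one that gives (R) is used.

Step 1
Reactants: 1 3-bromo-5-methoxyphenol
Product: 2 1-(benzyloxy)-3-bromo-5-methoxybenzene
Conditions: BnBr, K2CO3, DMF, rt
Reagents that add atoms: benzyl bromide, BrCc1ccccc1
Why: Williamson ether synthesis, in which the phenoxide formed by K2CO3 is O-alkylated by the reactive benzylic bromide while the aryl bromide stays inert.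

Step 2
Reactants: 2 1-(benzyloxy)-3-bromo-5-methoxybenzene
Product: 4 2-[3-(benzyloxy)-5-methoxyphenyl]ethan-1-ol, via arylmagnesium bromide 3 (not isolated)
Conditions: Mg, I2 (cat.), THF, reflux; then ethylene oxide (THF solution), CuI (10 mol %), −30 °C to rt; 1 M HCl work-up
Reagents that add atoms: ethylene oxide, C1CO1
Why: Grignard formation followed by copper-catalysed SN2 opening of ethylene oxide is the classical two-carbon homologation of an aryl halide to a 2-arylethanol, and both ethers tolerate the organomagnesium reagent.

Step 3
Reactants: 4 2-[3-(benzyloxy)-5-methoxyphenyl]ethan-1-ol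
Product: 5 2-[3-(benzyloxy)-5-methoxyphenyl]acetaldehyde
Conditions: Dess–Martin periodinane, CH2Cl2, 0 °C to rt; crude aldehyde used at once
Reagents that add atoms: none
Why: Dess–Martin oxidation should stop cleanly at the aldehyde under neutral, anhydrous conditions, which suits an enolisable arylacetaldehyde.

Step 4
Reactants: 5 2-[3-(benzyloxy)-5-methoxyphenyl]acetaldehyde; 6 undec-1-ene
Product: 8 (R)-1-[3-(benzyloxy)-5-methoxyphenyl]tridecan-2-yl acetate, via racemic 1-bromoalkyl acetate 7 (not isolated)
Conditions: AcBr (1.05 equiv), CH2Cl2, 0 °C to rt, then concentrate; 6 (1.5 equiv), NiBr2·glyme (10 mol %), chiral bis(oxazoline) ligand (12 mol %, antipode giving (R)), (EtO)3SiH, K3PO4·H2O, Et2O/DMA, rt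
Reagents that add atoms: acetyl bromide, CC(Br)=O
Why: Acetyl bromide adds across the C=O of 5 to give racemic 7; a monovalent nickel species abstracts its bromine atom to give a planar α-acetoxyalkyl radical, while a bis(oxazoline)-bound divalent nickel hydride, formed from the silane and phosphate, inserts undec-1-ene in the anti-Markovnikov sense to give a primary undecylnickel species. Capture of the radical by this alkylnickel and reductive elimination from trivalent nickel form the C2–C3 bond; the closest known reaction type is the nickel-hydride-catalysed enantioconvergent hydroalkylation of terminal olefins with racemic 1-bromoalkyl esters, including its one-pot variant from an aldehyde and an acyl bromide. No ring is closed. The C2 stereocentre is set by the chiral ligand on nickel (catalyst control): both enantiomers of 7 converge on the same radical, and the acetate carbonyl offers nickel a second contact that distinguishes the acyloxy group from the two alkyl residues, so the selectivity does not rest on the small steric difference between arylmethyl and undecyl. The step needs linear regioselectivity, secured by the unbranched terminal olefin, and coupling in preference to loss of HBr toward the enol acetate or reduction of the C–Br bond, favoured by the mild heterogeneous base and room temperature. The ligand antipode that delivers (R) would be confirmed on the first run by Mosher ester analysis of the derived alcohol.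

Step 5
Reactants: 8 (R)-1-[3-(benzyloxy)-5-methoxyphenyl]tridecan-2-yl acetate
Product: 9 (R)-1-(3-hydroxy-5-methoxyphenyl)tridecan-2-yl acetate
Conditions: H2 (1 atm), 10% Pd/C, EtOAc, rt
Reagents that add atoms: none
Why: Catalytic hydrogenolysis cleaves the benzylic C–O bond of the aryl benzyl ether, whereas the acetate sits on a homobenzylic carbon and is not hydrogenolysed, so ester and stereocentre should remain untouched.

Compound list
1 | 3-bromo-5-methoxyphenol | COc1cc(O)cc(Br)c1 | starting material
2 | 1-(benzyloxy)-3-bromo-5-methoxybenzene | COc1cc(Br)cc(OCc2ccccc2)c1 | intermediate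
3 | [3-(benzyloxy)-5-methoxyphenyl]magnesium bromide | COc1cc([Mg]Br)cc(OCc2ccccc2)c1 | intermediate
4 | 2-[3-(benzyloxy)-5-methoxyphenyl]ethan-1-ol | COc1cc(CCO)cc(OCc2ccccc2)c1 | intermediate
5 | 2-[3-(benzyloxy)-5-methoxyphenyl]acetaldehyde | COc1cc(CC=O)cc(OCc2ccccc2)c1 | intermediate
6 | undec-1-ene | C=CCCCCCCCCC | starting material
7 | racemic 1-bromo-2-[3-(benzyloxy)-5-methoxyphenyl]ethyl acetate | CC(=O)OC(Br)Cc1cc(OC)cc(OCc2ccccc2)c1 | intermediate
8 | (R)-1-[3-(benzyloxy)-5-methoxyphenyl]tridecan-2-yl acetate | CCCCCCCCCCC[C@H](Cc1cc(OC)cc(OCc2ccccc2)c1)OC(C)=O | intermediate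
9 | (R)-1-(3-hydroxy-5-methoxyphenyl)tridecan-2-yl acetate | CCCCCCCCCCC[C@H](Cc1cc(O)cc(OC)c1)OC(C)=O | target

Total step count: 5. Longest linear sequence: 5 steps (1 to 9).

Steps most likely to fail

Step 4. The bromoacetate formed in the flask may lose HBr toward the conjugated enol acetate, since its β-hydrogens are benzylic. The C–Br bond may also be reduced before coupling, or the small acetyl group may give weak enantiocontrol. The fallback forms the same C2–C3 bond by a 1,2-metallate rearrangement. Alcohol 4 would be carbamoylated (N,N-diisopropylcarbamoyl chloride, Et3N, toluene, reflux) to 2-[3-(benzyloxy)-5-methoxyphenyl]ethyl N,N-diisopropylcarbamate F1. Undec-1-ene 6 would be hydroborated with pinacolborane ([Ir(cod)Cl]2, dppm, CH2Cl2, rt) to 4,4,5,5-tetramethyl-2-undecyl-1,3,2-dioxaborolane F2. Deprotonation of F1 with s-BuLi/(+)-sparteine (Et2O, −78 °C) should give the configurationally stable (R)-α-lithio carbamate F3. This should take up F2 with retention to give the lithium boronate complex F4. On warming with MgBr2·OEt2 the undecyl group should migrate from boron to carbon with inversion, expelling the carbamate, to give the (R)-secondary boronic ester F5. Oxidation with NaOH/H2O2 (retention) should give (R)-1-[3-(benzyloxy)-5-methoxyphenyl]tridecan-2-ol F6. Acetylation (Ac2O, pyridine, DMAP, CH2Cl2) returns to the route at 8.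

Step 3. The enolisable, electron-rich arylacetaldehyde may self-condense or oxidise in air during oxidation and isolation. The fallback reaches the aldehyde without an oxidation, setting out from bromide 2. Suzuki–Miyaura coupling with (E)-2-(2-ethoxyvinyl)-4,4,5,5-tetramethyl-1,3,2-dioxaborolane (Pd(PPh3)4, K2CO3, dioxane/H2O, 80 °C) should give the storable (E)-1-(benzyloxy)-3-(2-ethoxyvinyl)-5-methoxybenzene F7. Mild hydrolysis (aqueous HCl, THF, rt) just before use releases the aldehyde and returns to the route at 5.

Step 2. Grignard formation may start sluggishly or give biaryl homocoupling, and the epoxide may be opened by bromide in place of the aryl group. The fallback sets out from bromide 2. Palladium-catalysed α-arylation of the lithium enolate of tert-butyl acetate (LiHMDS, Pd(dba)2, P(t-Bu)3, toluene, rt) should give tert-butyl 2-[3-(benzyloxy)-5-methoxyphenyl]acetate F8. Reduction with LiAlH4 (THF, 0 °C to rt) returns to the route at 4.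

Further compounds
F1 | step 4 | 2-[3-(benzyloxy)-5-methoxyphenyl]ethyl N,N-diisopropylcarbamate | COc1cc(CCOC(=O)N(C(C)C)C(C)C)cc(OCc2ccccc2)c1
F2 | step 4 | 4,4,5,5-tetramethyl-2-undecyl-1,3,2-dioxaborolane | CCCCCCCCCCCB1OC(C)(C)C(C)(C)O1
F3 | step 4 | (R)-2-[3-(benzyloxy)-5-methoxyphenyl]-1-lithioethyl N,N-diisopropylcarbamate | [Li][C@H](Cc1cc(OC)cc(OCc2ccccc2)c1)OC(=O)N(C(C)C)C(C)C
F4 | step 4 | lithium boronate complex of F3 and F2, (R) at carbon | [Li+].CCCCCCCCCCC[B-]1(OC(C)(C)C(C)(C)O1)[C@H](Cc1cc(OC)cc(OCc2ccccc2)c1)OC(=O)N(C(C)C)C(C)C
F5 | step 4 | (R)-2-{1-[3-(benzyloxy)-5-methoxyphenyl]tridecan-2-yl}-4,4,5,5-tetramethyl-1,3,2-dioxaborolane | CCCCCCCCCCC[C@H](Cc1cc(OC)cc(OCc2ccccc2)c1)B1OC(C)(C)C(C)(C)O1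
F6 | step 4 | (R)-1-[3-(benzyloxy)-5-methoxyphenyl]tridecan-2-ol | CCCCCCCCCCC[C@H](Cc1cc(OC)cc(OCc2ccccc2)c1)O
F7 | step 3 | (E)-1-(benzyloxy)-3-(2-ethoxyvinyl)-5-methoxybenzene | CCO/C=C/c1cc(OC)cc(OCc2ccccc2)c1
F8 | step 2 | tert-butyl 2-[3-(benzyloxy)-5-methoxyphenyl]acetate | COc1cc(CC(=O)OC(C)(C)C)cc(OCc2ccccc2)c1
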